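**Strategy.** The quinone (ring B: C1=O, C2 and C3 methoxylated, C4=O, C5 bonded to chroman C3, C6–H) is disconnected at C5=C6. This is the enone bond of an aldol condensation between C5, the α-carbon of the C4 ketone, and a C6 aldehyde. The cis-2,3-dimethoxy-ene-1,4-dione C1–C4 that holds both partners in reach is latent in a 3,4-dimethoxyfuran. In one flask, dimethyldioxirane opens a 2-(dimethoxymethyl)-5-(chroman-3-ylmethyl)-3,4-dimethoxyfuran to the Z-enetrione acetal; aqueous acid then frees the aldehyde, closes ring B by aldol condensation and removes the phenol protecting group. The stereocentre (3S) is set earlier by Evans alkylation and lies β to the reacting ketone.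

Key step: step 12

Remark: ring A is the benzene ring and ring C the dihydropyran ring of the chroman; 3,4-dimethoxyfuran is taken as a catalogue compound and dimethyldioxirane as a freshly prepared acetone solution.

**Step 1**
Reactants: 1 syringaldehyde
Product: 2 3,5-dimethoxy-4-(methoxymethoxy)benzaldehyde
Conditions: MOMCl, i-Pr2NEt, CH2Cl2, 0 °C to rt
Reagents that add atoms: chloromethyl methyl ether, COCCl
Why: O-alkylation of the phenol with the reactive α-chloro ether (MOM protection) should give an ether that survives the hydride, enolate, organolithium and palladium steps and is cleaved in the final acid treatment.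

**Step 2**
Reactants: 2 3,5-dimethoxy-4-(methoxymethoxy)benzaldehyde
Product: 3 2-bromo-3,5-dimethoxy-4-(methoxymethoxy)benzaldehyde
Conditions: NBS, DMF, rt
Reagents that add atoms: N-bromosuccinimide, O=C1CCC(=O)N1Br
Why: Electrophilic aromatic bromination should go to C2 (equivalent to C6), the only free ring position and ortho/para to the two methoxy groups, as in the 2-bromination of 3,4,5-trialkoxybenzaldehydes.

**Step 3**
Reactants: 3 2-bromo-3,5-dimethoxy-4-(methoxymethoxy)benzaldehyde
Product: 4 [2-bromo-3,5-dimethoxy-4-(methoxymethoxy)phenyl]methanol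
Conditions: NaBH4, MeOH, 0 °C
Reagents that add atoms: none
Why: Borohydride reduction of the aldehyde should leave the aryl bromide and the MOM ether untouched.

**Step 4**
Reactants: 4 [2-bromo-3,5-dimethoxy-4-(methoxymethoxy)phenyl]methanol
Product: 5 2-bromo-1-(bromomethyl)-3,5-dimethoxy-4-(methoxymethoxy)benzene
Conditions: CBr4, PPh3, CH2Cl2, 0 °C
Reagents that add atoms: carbon tetrabromide, BrC(Br)(Br)Br
Why: The Appel reaction should convert the benzylic alcohol into the bromide under neutral conditions that spare the MOM acetal.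

**Step 5**
Reactants: 6 3,4-dimethoxyfuran; 7 β-propiolactone (oxetan-2-one)
Product: 8 3-(3,4-dimethoxyfuran-2-yl)propanoic acid
Conditions: n-BuLi, THF, −78 to 0 °C; MgBr2·OEt2; CuBr·SMe2 (10 mol %), then 7, −30 to 0 °C; aq. HCl work-up
Reagents that add atoms: none
Why: α-Lithiation of the furan, transmetalation to the Grignard reagent and copper-catalysed SN2 opening of the β-lactone at its O-alkyl carbon should give the 3-substituted propanoic acid.

**Step 6**
Reactants: 8 3-(3,4-dimethoxyfuran-2-yl)propanoic acid; 9 (S)-4-benzyl-1,3-oxazolidin-2-one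
Product: 10 (4S)-4-benzyl-3-[3-(3,4-dimethoxyfuran-2-yl)propanoyl]-1,3-oxazolidin-2-one
Conditions: PivCl, Et3N, THF, −20 °C; then 9, LiCl, rt
Reagents that add atoms: none
Why: N-Acylation of the oxazolidinone through the mixed pivalic anhydride under LiCl/Et3N activation should give the imide without exposing the furan to strong acid.

**Step 7**
Reactants: 10 (4S)-4-benzyl-3-[3-(3,4-dimethoxyfuran-2-yl)propanoyl]-1,3-oxazolidin-2-one; 5 2-bromo-1-(bromomethyl)-3,5-dimethoxy-4-(methoxymethoxy)benzene
Product: 11 (4S)-4-benzyl-3-[(2S)-2-{[2-bromo-3,5-dimethoxy-4-(methoxymethoxy)phenyl]methyl}-3-(3,4-dimethoxyfuran-2-yl)propanoyl]-1,3-oxazolidin-2-one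
Conditions: NaHMDS, THF, −78 °C; then 5, −78 to −40 °C
Reagents that add atoms: none
Why: Evans asymmetric alkylation: the chelated sodium (Z)-enolate should be benzylated on the face opposite the C4 benzyl group of the auxiliary, which sets the (2S) centre that becomes chroman C3.

**Step 8**
Reactants: 11 the alkylated imide
Product: 12 (2S)-2-{[2-bromo-3,5-dimethoxy-4-(methoxymethoxy)phenyl]methyl}-3-(3,4-dimethoxyfuran-2-yl)propan-1-ol
Conditions: LiBH4, H2O (1 equiv), Et2O, 0 °C
Reagents that add atoms: none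
Why: Reductive cleavage of the imide with LiBH4 should give the primary alcohol without epimerisation and release the auxiliary for recovery.

**Step 9**
Reactants: 12 the bromo alcohol
Product: 13 (3S)-3-[(3,4-dimethoxyfuran-2-yl)methyl]-6,8-dimethoxy-7-(methoxymethoxy)-3,4-dihydro-2H-chromene
Conditions: Pd(OAc)2 (5 mol %), tBuXPhos (2-di-tert-butylphosphino-2',4',6'-triisopropylbiphenyl, 6 mol %), Cs2CO3, toluene, 80 °C
Reagents that add atoms: none
Why: Intramolecular Buchwald–Hartwig etherification: oxidative addition of the aryl bromide to zerovalent palladium, alkoxide binding and C–O reductive elimination should close ring C at O1–C8a without touching the stereocentre.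

**Step 10**
Reactants: 13 the furylmethyl chroman
Product: 14 5-{[(3S)-6,8-dimethoxy-7-(methoxymethoxy)-3,4-dihydro-2H-chromen-3-yl]methyl}-3,4-dimethoxyfuran-2-carbaldehyde
Conditions: n-BuLi, THF, −78 to −30 °C; DMF; aq. NH4Cl
Reagents that add atoms: N,N-dimethylformamide, CN(C)C=O
Why: The single furan α-hydrogen is the most acidic site, so α-lithiation followed by formylation with DMF should give the 2-furaldehyde that carries the future C6.

**Step 11**
Reactants: 14 the furaldehyde
Product: 15 2-(dimethoxymethyl)-5-{[(3S)-6,8-dimethoxy-7-(methoxymethoxy)-3,4-dihydro-2H-chromen-3-yl]methyl}-3,4-dimethoxyfuran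
Conditions: HC(OMe)3, MeOH, PPTS (cat.), rt; Et3N quench
Reagents that add atoms: trimethyl orthoformate, COC(OC)OC; methanol (solvent, exchanges with the orthoformate), CO
Why: Orthoformate-driven acetalisation should mask the aldehyde so that the furan can be oxidised without Baeyer–Villiger or deformylation pathways.

**Step 12**
Reactants: 15 the furan acetal
Product: 19 5-[(3S)-7-hydroxy-6,8-dimethoxy-3,4-dihydro-2H-chromen-3-yl]-2,3-dimethoxycyclohexa-2,5-diene-1,4-dione (target), via enetrione acetal 16 (not isolated), via ketoaldehyde 17 (not isolated), via aldol 18 (not isolated)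
Conditions: dimethyldioxirane (1.0 equiv), acetone, −78 to 0 °C; evaporate; TFA–CH2Cl2–H2O (10:10:1), 0 °C to rt, dilute
Reagents that add atoms: dimethyldioxirane, CC1(C)OO1
Why: Dimethyldioxirane should epoxidise the electron-rich furan, and the epoxide should collapse to the (Z)-2-ene-1,4-dione 16, the standard oxidative unmasking of a furan. Aqueous acid should then hydrolyse the α-keto acetal and the MOM ether to 17, the C4 ketone should enolise toward C5 (its only α-carbon) and add to the C6 aldehyde, and loss of water from aldol 18 should give the C5=C6 bond directly at the quinone oxidation level; the closest known reaction type is the acid-mediated intramolecular aldol condensation of a 1,2-dicarbonyl compound with a ketone. Ring B closes in the 6-(enolendo)-exo-trig mode. No stereocentre is formed, and chroman C3 is β to the enolising ketone and is not touched. The step needs the Z geometry of C2=C3, which the furan ring dictates, and six-ring over five-ring closure (C5 onto the C1 ketone), which is secured by the higher electrophilicity of the aldehyde, the disfavoured 5-(enolendo)-exo-trig mode and the irreversible dehydration to the quinone.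

**Compound list**
1 | syringaldehyde (4-hydroxy-3,5-dimethoxybenzaldehyde) | COc1cc(C=O)cc(OC)c1O | starting material
2 | 3,5-dimethoxy-4-(methoxymethoxy)benzaldehyde | COCOc1c(OC)cc(C=O)cc1OC | intermediate
3 | 2-bromo-3,5-dimethoxy-4-(methoxymethoxy)benzaldehyde | COCOc1c(OC)cc(C=O)c(Br)c1OC | intermediate
4 | [2-bromo-3,5-dimethoxy-4-(methoxymethoxy)phenyl]methanol | COCOc1c(OC)cc(CO)c(Br)c1OC | intermediate
5 | 2-bromo-1-(bromomethyl)-3,5-dimethoxy-4-(methoxymethoxy)benzene | COCOc1c(OC)cc(CBr)c(Br)c1OC | intermediate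
6 | 3,4-dimethoxyfuran | COc1cocc1OC | starting material
7 | β-propiolactone (oxetan-2-one) | O=C1CCO1 | starting material
8 | 3-(3,4-dimethoxyfuran-2-yl)propanoic acid | COc1coc(CCC(=O)O)c1OC | intermediate
9 | (S)-4-benzyl-1,3-oxazolidin-2-one | O=C1N[C@@H](Cc2ccccc2)CO1 | starting material
10 | (4S)-4-benzyl-3-[3-(3,4-dimethoxyfuran-2-yl)propanoyl]-1,3-oxazolidin-2-one | COc1coc(CCC(=O)N2[C@@H](Cc3ccccc3)COC2=O)c1OC | intermediate
11 | (4S)-4-benzyl-3-[(2S)-2-{[2-bromo-3,5-dimethoxy-4-(methoxymethoxy)phenyl]methyl}-3-(3,4-dimethoxyfuran-2-yl)propanoyl]-1,3-oxazolidin-2-one | COc1coc(C[C@@H](C(=O)N2[C@@H](Cc3ccccc3)COC2=O)Cc4cc(OC)c(OCOC)c(OC)c4Br)c1OC | intermediate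
12 | (2S)-2-{[2-bromo-3,5-dimethoxy-4-(methoxymethoxy)phenyl]methyl}-3-(3,4-dimethoxyfuran-2-yl)propan-1-ol | COc1coc(C[C@@H](CO)Cc2cc(OC)c(OCOC)c(OC)c2Br)c1OC | intermediate
13 | (3S)-3-[(3,4-dimethoxyfuran-2-yl)methyl]-6,8-dimethoxy-7-(methoxymethoxy)-3,4-dihydro-2H-chromene | COc1coc(C[C@H]2COc3c(cc(OC)c(OCOC)c3OC)C2)c1OC | intermediate
14 | 5-{[(3S)-6,8-dimethoxy-7-(methoxymethoxy)-3,4-dihydro-2H-chromen-3-yl]methyl}-3,4-dimethoxyfuran-2-carbaldehyde | O=Cc1oc(C[C@H]2COc3c(cc(OC)c(OCOC)c3OC)C2)c(OC)c1OC | intermediate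
15 | 2-(dimethoxymethyl)-5-{[(3S)-6,8-dimethoxy-7-(methoxymethoxy)-3,4-dihydro-2H-chromen-3-yl]methyl}-3,4-dimethoxyfuran | COC(OC)c1oc(C[C@H]2COc3c(cc(OC)c(OCOC)c3OC)C2)c(OC)c1OC | intermediate
16 | (3Z)-6-[(3S)-6,8-dimethoxy-7-(methoxymethoxy)-3,4-dihydro-2H-chromen-3-yl]-1,1,3,4-tetramethoxyhex-3-ene-2,5-dione (enetrione acetal, formed in the flask) | COC(OC)C(=O)/C(OC)=C(/OC)C(=O)C[C@H]1COc2c(cc(OC)c(OCOC)c2OC)C1 | intermediate
17 | (3Z)-6-[(3S)-7-hydroxy-6,8-dimethoxy-3,4-dihydro-2H-chromen-3-yl]-3,4-dimethoxy-2,5-dioxohex-3-enal (ketoaldehyde, formed in the flask) | O=CC(=O)/C(OC)=C(/OC)C(=O)C[C@H]1COc2c(cc(OC)c(O)c2OC)C1 | intermediate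
18 | 6-hydroxy-5-[(3S)-7-hydroxy-6,8-dimethoxy-3,4-dihydro-2H-chromen-3-yl]-2,3-dimethoxycyclohex-2-ene-1,4-dione (aldol, mixture at C5 and C6, formed in the flask) | COC1=C(OC)C(=O)C([C@H]2COc3c(cc(OC)c(O)c3OC)C2)C(O)C1=O | intermediate
19 | 5-[(3S)-7-hydroxy-6,8-dimethoxy-3,4-dihydro-2H-chromen-3-yl]-2,3-dimethoxycyclohexa-2,5-diene-1,4-dione | COC1=C(OC)C(=O)C([C@H]2COc3c(cc(OC)c(O)c3OC)C2)=CC1=O | target

**Step count.** Total: 12 steps. Longest linear sequence: 10 steps (steps 1–4 and 7–12, from syringaldehyde).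

**Steps most likely to fail**

Step 12 (furan unmasking and aldol condensation). The acid needed to hydrolyse the α-keto acetal may also hydrolyse the vinylogous-ester methoxy groups or degrade the quinone, and the enetrione may be diverted into five-ring aldol products or isomerise at C2=C3 before it cyclises. The fallback sets out from 13 and returns at 19, closing the same C5–C6 bond by a pericyclic route. C5 lithiation of 13 (n-BuLi, THF) and quench with MeI would give the 2-methylfuran F1. Dimethyldioxirane would open it to the (Z)-enedione F2. TMSOTf/Et3N would give the bis(trimethylsilyl enol ether) triene F3. Heating in toluene should close ring B by thermal disrotatory 6π-electrocyclisation to the cyclohexa-1,3-diene F4, which DDQ (1 equiv, 0 °C) should dehydrogenate to the bis(silyloxy)arene F5. TFA–H2O would remove the silyl and MOM groups to give the hydroquinone F6, and Ag2O should oxidise F6 to 19 without touching ring A.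

Step 5 (copper-catalysed opening of β-propiolactone). The furyl group may transfer sluggishly from copper, or the organometallic may attack the lactone carbonyl instead of the O-alkyl carbon. The fallback sets out from 6 and returns at 10, bypassing acid 8. Lithiation of 6 and quench with DMF would give the furaldehyde F7. Horner–Wadsworth–Emmons olefination with (S)-4-benzyl-3-[(diethoxyphosphoryl)acetyl]-1,3-oxazolidin-2-one (LiCl, i-Pr2NEt, MeCN) would give the (E)-N-enoyl oxazolidinone F8. Hydrogenation of the conjugated double bond (H2, Pd/C, EtOAc) would give 10.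

Step 9 (palladium-catalysed etherification). β-Hydride elimination from the palladium alkoxide, giving reduction of the C–Br bond and oxidation of the alcohol, or slow reductive elimination at the di-ortho-substituted, electron-rich aryl group may outrun ring closure. The fallback sets out from 12 and returns at 13. Palladium-catalysed hydroxylation of the aryl bromide (Pd2(dba)3, tBuXPhos, KOH, dioxane–H2O, 100 °C), whose nucleophile has no β-hydrogen, would give the phenol F9. Mitsunobu cyclisation (PPh3, DIAD, THF) onto the primary alcohol would then close ring C to 13.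

**Further compounds**
F1 | step 12 | (3S)-3-[(3,4-dimethoxy-5-methylfuran-2-yl)methyl]-6,8-dimethoxy-7-(methoxymethoxy)-3,4-dihydro-2H-chromene | Cc1oc(C[C@H]2COc3c(cc(OC)c(OCOC)c3OC)C2)c(OC)c1OC
F2 | step 12 | (3Z)-1-[(3S)-6,8-dimethoxy-7-(methoxymethoxy)-3,4-dihydro-2H-chromen-3-yl]-3,4-dimethoxyhex-3-ene-2,5-dione | CC(=O)/C(OC)=C(/OC)C(=O)C[C@H]1COc2c(cc(OC)c(OCOC)c2OC)C1
F3 | step 12 | (3Z)-1-[(3S)-6,8-dimethoxy-7-(methoxymethoxy)-3,4-dihydro-2H-chromen-3-yl]-3,4-dimethoxy-2,5-bis(trimethylsilyloxy)hexa-1,3,5-triene (enol ether geometry at C1 open) | C=C(O[Si](C)(C)C)/C(OC)=C(/OC)C(O[Si](C)(C)C)=C[C@H]1COc2c(cc(OC)c(OCOC)c2OC)C1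
F4 | step 12 | (3S)-3-[3,4-dimethoxy-2,5-bis(trimethylsilyloxy)cyclohexa-2,4-dien-1-yl]-6,8-dimethoxy-7-(methoxymethoxy)-3,4-dihydro-2H-chromene (mixture at the ring carbon) | COC1=C(O[Si](C)(C)C)CC([C@H]2COc3c(cc(OC)c(OCOC)c3OC)C2)C(O[Si](C)(C)C)=C1OC
F5 | step 12 | (3S)-3-[3,4-dimethoxy-2,5-bis(trimethylsilyloxy)phenyl]-6,8-dimethoxy-7-(methoxymethoxy)-3,4-dihydro-2H-chromene | COc1c(OC)c(O[Si](C)(C)C)c([C@H]2COc3c(cc(OC)c(OCOC)c3OC)C2)cc1O[Si](C)(C)C
F6 | step 12 | 5-[(3S)-7-hydroxy-6,8-dimethoxy-3,4-dihydro-2H-chromen-3-yl]-2,3-dimethoxybenzene-1,4-diol | COc1c(OC)c(O)c([C@H]2COc3c(cc(OC)c(O)c3OC)C2)cc1O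
F7 | step 5 | 3,4-dimethoxyfuran-2-carbaldehyde | COc1coc(C=O)c1OC
F8 | step 5 | (4S)-4-benzyl-3-[(2E)-3-(3,4-dimethoxyfuran-2-yl)prop-2-enoyl]-1,3-oxazolidin-2-one | COc1coc(/C=C/C(=O)N2[C@@H](Cc3ccccc3)COC2=O)c1OC
F9 | step 9 | 2-[(2S)-2-(hydroxymethyl)-3-(3,4-dimethoxyfuran-2-yl)propyl]-4,6-dimethoxy-5-(methoxymethoxy)phenol | COc1coc(C[C@@H](CO)Cc2cc(OC)c(OCOC)c(OC)c2O)c1OC
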